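**Strategy**

Everything rests on cutting ring C of the flavone at O1–C8a, C4–C4a and O1–C2. In one fluoride-triggered operation a ring A aryne (C4a≡C8a) inserts into the C–O bond of an arylpropiolic acid: oxygen adds at C8a, the acyl group shifts to C4a, and the freed phenoxide closes the pyranone. The step exploits the placement of O1 and C4 on the adjacent ring A carbons C8a and C4a, the latter next to the C5 oxygen, which polarises the aryne toward attack at C8a. The precursor is a fully substituted o-silylaryl triflate carrying only C1'' of the side chain, as CH2OTIPS; the stereogenic chain is added later by asymmetric allylboration of the 8-carbaldehyde and benzylic deoxygenation.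

Key step: step 11

Assumption: the stereocentre of the target is C2'' of the hexyl chain and is R. TRIP-type phosphoric acids are taken to deliver allyl groups to the Re face of aryl aldehydes with the (R)-acid, so the (S)-acid is used in step 18.

**Ring A fragment (aryne precursor)**

Step 1
Reactants: 1 2,4,6-trihydroxybenzaldehyde
Product: 2 2-hydroxy-4,6-bis(methoxymethoxy)benzaldehyde
Conditions: MOMCl (2.2 equiv), i-Pr2NEt, CH2Cl2, 0 °C → rt
Reagents that add atoms: chloromethyl methyl ether, COCCl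
Why: Williamson-type O-alkylation takes the para hydroxyl and one ortho hydroxyl, after which the remaining ortho hydroxyl is held in a hydrogen bond to the formyl oxygen and is not alkylated by an amine base.

Step 2
Reactants: 2 2-hydroxy-4,6-bis(methoxymethoxy)benzaldehyde
Product: 3 2-formyl-3,5-bis(methoxymethoxy)phenyl N,N-diethylcarbamate
Conditions: NaH, THF, 0 °C; Et2NCOCl, rt → 50 °C
Reagents that add atoms: N,N-diethylcarbamoyl chloride, CCN(CC)C(Cl)=O
Why: O-acylation of the sodium phenoxide by a carbamoyl chloride installs the strongest oxygen-based directing group for the later ortho-metalation; the aldehyde has no enolisable hydrogen.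

Step 3
Reactants: 3 2-formyl-3,5-bis(methoxymethoxy)phenyl N,N-diethylcarbamate
Product: 4 2-(hydroxymethyl)-3,5-bis(methoxymethoxy)phenyl N,N-diethylcarbamate
Conditions: NaBH4, MeOH–THF, 0 °C
Reagents that add atoms: none
Why: Borohydride reduction of the aryl aldehyde; the N,N-dialkyl carbamate is inert to hydride and, unlike an N-monoalkyl carbamate, is not transferred to the new benzylic alkoxide.

Step 4
Reactants: 4 2-(hydroxymethyl)-3,5-bis(methoxymethoxy)phenyl N,N-diethylcarbamate
Product: 5 3,5-bis(methoxymethoxy)-2-{[(triisopropylsilyl)oxy]methyl}phenyl N,N-diethylcarbamate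
Conditions: TIPSCl, imidazole, DMF, rt
Reagents that add atoms: chlorotriisopropylsilane, CC(C)[Si](Cl)(C(C)C)C(C)C
Why: Silylation of the primary benzylic alcohol; the triisopropylsilyl ether shields the benzylic hydrogens from the alkyllithium of step 5 and is the common silyl ether most resistant to the fluoride of step 11.

Step 5
Reactants: 5 3,5-bis(methoxymethoxy)-2-{[(triisopropylsilyl)oxy]methyl}phenyl N,N-diethylcarbamate
Product: 7 3,5-bis(methoxymethoxy)-2-{[(triisopropylsilyl)oxy]methyl}-6-(trimethylsilyl)phenyl N,N-diethylcarbamate, via aryllithium 6 (not isolated)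
Conditions: s-BuLi, TMEDA, THF, −78 °C; then TMSCl, −78 °C → rt
Reagents that add atoms: chlorotrimethylsilane, C[Si](C)(C)Cl
Why: Directed ortho-metalation: carbamate and the neighbouring methoxymethoxy group together direct lithiation to the ring CH between them (the later C4a), the other ortho position of the carbamate being substituted, and the aryllithium is silylated at −78 °C before an anionic Fries shift can set in.

Step 6
Reactants: 7 3,5-bis(methoxymethoxy)-2-{[(triisopropylsilyl)oxy]methyl}-6-(trimethylsilyl)phenyl N,N-diethylcarbamate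
Product: 8 3,5-bis(methoxymethoxy)-2-{[(triisopropylsilyl)oxy]methyl}-6-(trimethylsilyl)phenol
Conditions: LiAlH4, THF, 0 °C → reflux; Rochelle salt work-up
Reagents that add atoms: none
Why: Reductive cleavage of the aryl carbamate by hydride attack at the carbonyl releases the phenol, while the aryl–silicon bond, the acetals and the silyl ether are inert to hydride.

Step 7
Reactants: 8 3,5-bis(methoxymethoxy)-2-{[(triisopropylsilyl)oxy]methyl}-6-(trimethylsilyl)phenol
Product: 9 3,5-bis(methoxymethoxy)-2-{[(triisopropylsilyl)oxy]methyl}-6-(trimethylsilyl)phenyl trifluoromethanesulfonate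
Conditions: Tf2O, pyridine, CH2Cl2, −20 → 0 °C
Reagents that add atoms: trifluoromethanesulfonic anhydride, O=S(=O)(OS(=O)(=O)C(F)(F)F)C(F)(F)F
Why: O-sulfonylation of the hindered phenol under pyridine buffering gives the o-silylaryl triflate required for fluoride-induced aryne generation.

**Ring B fragment (arylpropiolic acid)**

Step 8
Reactants: 10 2,4-dihydroxybenzaldehyde
Product: 11 2,4-bis(methoxymethoxy)benzaldehyde
Conditions: NaH, DMF, 0 °C; MOMCl (2.5 equiv), rt
Reagents that add atoms: chloromethyl methyl ether, COCCl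
Why: Williamson-type alkylation of the disodium salt protects both phenols, the stronger base overriding the hydrogen bond of the ortho hydroxyl.

Step 9
Reactants: 11 2,4-bis(methoxymethoxy)benzaldehyde
Product: 12 1-ethynyl-2,4-bis(methoxymethoxy)benzene
Conditions: dimethyl (1-diazo-2-oxopropyl)phosphonate, K2CO3, MeOH, rt
Reagents that add atoms: dimethyl (1-diazo-2-oxopropyl)phosphonate, COP(=O)(OC)C(=[N+]=[N-])C(C)=O
Why: Ohira–Bestmann (Seyferth–Gilbert) homologation converts the aldehyde into the terminal alkyne under mildly basic conditions that leave the acetals untouched.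

Step 10
Reactants: 12 1-ethynyl-2,4-bis(methoxymethoxy)benzene
Product: 14 3-[2,4-bis(methoxymethoxy)phenyl]prop-2-ynoic acid, via lithium acetylide 13 (not isolated)
Conditions: n-BuLi, THF, −78 °C; CO2; cold 1 M HCl to pH 2
Reagents that add atoms: carbon dioxide, O=C=O
Why: Deprotonation of the terminal alkyne and carboxylation of the lithium acetylide is the standard entry to arylpropiolic acids; brief cold acidification spares the aryl acetals.

**Key step**

Step 11
Reactants: 9 3,5-bis(methoxymethoxy)-2-{[(triisopropylsilyl)oxy]methyl}-6-(trimethylsilyl)phenyl trifluoromethanesulfonate; 14 3-[2,4-bis(methoxymethoxy)phenyl]prop-2-ynoic acid (1.2 equiv)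
Product: 18 2-[2,4-bis(methoxymethoxy)phenyl]-5,7-bis(methoxymethoxy)-8-{[(triisopropylsilyl)oxy]methyl}-4H-chromen-4-one, via aryne 15 (not isolated), via aryl anion ester 16 (not isolated), via ynone phenoxide 17 (not isolated)
Conditions: CsF (4 equiv), THF, 125 °C, sealed tube
Reagents that add atoms: none
Why: Fluoride removes the trimethylsilyl group of 9 and triflate leaves to give aryne 15; the caesium carboxylate of 14 adds through oxygen at C8a, the C4a aryl anion 16 attacks its own ester carbonyl through a four-membered transition state (anionic O-to-C acyl shift) to give ynone phenoxide 17, and the vinyl anion formed on ring closure is protonated to 18. The closest known reaction type is the fluoride-induced insertion of arynes into the C–O bond of carboxylic acids, which with arylpropiolic acids continues to flavones. Ring C is closed by 6-endo-dig oxa-Michael addition of the C8a phenoxide to the ynone, forming O1–C2. No stereocentre is created. The step needs oxygen to add at C8a and not at C4a, which the C5 methoxymethoxy group secures by distorting the aryne so that the nucleophile enters meta to it and the charge develops ortho to it; the C8 substituent is only a CH2OTIPS group, with no alkene for an aryne ene reaction. Acyl transfer must also outrun protonation of 16, which the high temperature and the aprotic medium favour.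

**From the flavone core to the target**

Step 12
Reactants: 18 2-[2,4-bis(methoxymethoxy)phenyl]-5,7-bis(methoxymethoxy)-8-{[(triisopropylsilyl)oxy]methyl}-4H-chromen-4-one
Product: 19 2-[2,4-bis(methoxymethoxy)phenyl]-8-(hydroxymethyl)-5,7-bis(methoxymethoxy)-4H-chromen-4-one
Conditions: TBAF, AcOH, THF, 0 °C → rt
Reagents that add atoms: none
Why: Fluoride desilylation of the only silyl ether present; acetic acid buffering protects the pyranone from alkoxide attack at C2.

Step 13
Reactants: 19 2-[2,4-bis(methoxymethoxy)phenyl]-8-(hydroxymethyl)-5,7-bis(methoxymethoxy)-4H-chromen-4-one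
Product: 20 2-[2,4-bis(methoxymethoxy)phenyl]-5,7-bis(methoxymethoxy)-4-oxo-4H-chromene-8-carbaldehyde
Conditions: activated MnO2, CH2Cl2, rt
Reagents that add atoms: none
Why: Chemoselective oxidation of a benzylic alcohol by MnO2 stops at the aldehyde and leaves the acetals and the pyranone alone.

Step 14
Reactants: 21 6-methylhept-5-en-2-one
Product: 22 2,6-dimethylhept-5-en-2-ol
Conditions: MeMgBr, THF, 0 °C
Reagents that add atoms: methylmagnesium bromide, C[Mg]Br
Why: Grignard addition to the methyl ketone builds the tertiary carbinol of the chain terminus.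

Step 15
Reactants: 22 2,6-dimethylhept-5-en-2-ol
Product: 23 [(2,6-dimethylhept-5-en-2-yl)oxy]triethylsilane
Conditions: TESOTf, 2,6-lutidine, CH2Cl2, −78 → 0 °C
Reagents that add atoms: triethylsilyl trifluoromethanesulfonate, CC[Si](CC)(CC)OS(=O)(=O)C(F)(F)F
Why: Silyl triflate silylation of the tertiary alcohol, so that only one hydroxyl is free when the xanthate is made in step 19.

Step 16
Reactants: 23 [(2,6-dimethylhept-5-en-2-yl)oxy]triethylsilane
Product: 24 (2E)-2,6-dimethyl-6-[(triethylsilyl)oxy]hept-2-en-1-ol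
Conditions: SeO2 (cat.), t-BuOOH, salicylic acid (cat.), CH2Cl2, rt
Reagents that add atoms: selenium dioxide (catalytic oxygen carrier), O=[Se]=O; tert-butyl hydroperoxide (terminal oxidant), CC(C)(C)OO
Why: Selenium dioxide allylic oxidation (ene reaction, then [2,3]-sigmatropic shift) hydroxylates the (E)-methyl group of the gem-dimethyl alkene and so fixes the olefin geometry needed for step 18.

Step 17
Reactants: 24 (2E)-2,6-dimethyl-6-[(triethylsilyl)oxy]hept-2-en-1-ol
Product: 25 2-{(2E)-2,6-dimethyl-6-[(triethylsilyl)oxy]hept-2-en-1-yl}-4,4,5,5-tetramethyl-1,3,2-dioxaborolane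
Conditions: B2pin2, Pd(MeCN)4(BF4)2 (5 mol%), DMSO–MeOH, rt → 40 °C
Reagents that add atoms: bis(pinacolato)diboron, CC1(C)OB(B2OC(C)(C)C(C)(C)O2)OC1(C)C
Why: Palladium-catalysed borylation of an allylic alcohol with a diboron reagent replaces the hydroxyl at the primary terminus and is expected to keep the (E)-geometry.

Step 18
Reactants: 20 2-[2,4-bis(methoxymethoxy)phenyl]-5,7-bis(methoxymethoxy)-4-oxo-4H-chromene-8-carbaldehyde; 25 2-{(2E)-2,6-dimethyl-6-[(triethylsilyl)oxy]hept-2-en-1-yl}-4,4,5,5-tetramethyl-1,3,2-dioxaborolane (1.5 equiv)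
Product: 27 2-[2,4-bis(methoxymethoxy)phenyl]-8-{(1S,2S)-1-hydroxy-5-methyl-2-(prop-1-en-2-yl)-5-[(triethylsilyl)oxy]hexyl}-5,7-bis(methoxymethoxy)-4H-chromen-4-one, via borate ester 26 (not isolated)
Conditions: (S)-3,3'-bis(2,4,6-triisopropylphenyl)-1,1'-binaphthyl-2,2'-diyl hydrogen phosphate (5–10 mol%), 4 Å MS, toluene, −30 → 0 °C; aqueous work-up
Reagents that add atoms: none
Why: Chiral-phosphoric-acid-catalysed allylboration through a closed chair (Zimmerman–Traxler) transition state, in which the (E)-geometry of 25 gives the anti adduct and the (S)-acid directs the allyl group to the Si face of the aldehyde, setting C1'' as S and C2'' as S (the arrangement that is named 2''R once C1'' loses its oxygen); any syn diastereomer is removed by chromatography here.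

Step 19
Reactants: 27 2-[2,4-bis(methoxymethoxy)phenyl]-8-{(1S,2S)-1-hydroxy-5-methyl-2-(prop-1-en-2-yl)-5-[(triethylsilyl)oxy]hexyl}-5,7-bis(methoxymethoxy)-4H-chromen-4-one
Product: 28 O-{(1S,2S)-1-{2-[2,4-bis(methoxymethoxy)phenyl]-5,7-bis(methoxymethoxy)-4-oxo-4H-chromen-8-yl}-5-methyl-2-(prop-1-en-2-yl)-5-[(triethylsilyl)oxy]hexyl} S-methyl carbonodithioate
Conditions: NaHMDS, THF, −78 °C; CS2; MeI, −78 → 0 °C
Reagents that add atoms: carbon disulfide, S=C=S; iodomethane, CI
Why: Xanthate formation (alkoxide, CS2, S-methylation) at the only free hydroxyl gives the radical precursor without touching either stereocentre.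

Step 20
Reactants: 28 O-{(1S,2S)-1-{2-[2,4-bis(methoxymethoxy)phenyl]-5,7-bis(methoxymethoxy)-4-oxo-4H-chromen-8-yl}-5-methyl-2-(prop-1-en-2-yl)-5-[(triethylsilyl)oxy]hexyl} S-methyl carbonodithioate
Product: 29 2-[2,4-bis(methoxymethoxy)phenyl]-5,7-bis(methoxymethoxy)-8-{(2R)-5-methyl-2-(prop-1-en-2-yl)-5-[(triethylsilyl)oxy]hexyl}-4H-chromen-4-one
Conditions: Bu3SnH, Et3B (cat.), air, toluene, rt
Reagents that add atoms: none
Why: Barton–McCombie deoxygenation gives a stabilised benzylic radical that should be reduced by Bu3SnH much faster than it can close onto the neighbouring isopropenyl group, so C2'' is untouched and becomes R only through the change in substituent priority; room-temperature initiation avoids thermal xanthate elimination.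

Step 21
Reactants: 29 2-[2,4-bis(methoxymethoxy)phenyl]-5,7-bis(methoxymethoxy)-8-{(2R)-5-methyl-2-(prop-1-en-2-yl)-5-[(triethylsilyl)oxy]hexyl}-4H-chromen-4-one
Product: 31 2-(2,4-dihydroxyphenyl)-5,7-dihydroxy-8-[(2R)-5-hydroxy-5-methyl-2-(prop-1-en-2-yl)hexyl]-4H-chromen-4-one, via tetrakis(trimethylsilyl) ether 30 (not isolated)
Conditions: TMSOTf, 2,2'-bipyridyl, MeCN, 0 °C → rt; then TBAF, THF, rt; AcOH quench
Reagents that add atoms: none
Why: Silyl triflate–bipyridyl exchange converts the four aryl methoxymethyl ethers into aryl trimethylsilyl ethers under buffered, non-protic conditions that spare the isopropenyl group and the tertiary carbinol, and fluoride then cleaves all five silyl ethers.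

**Compound list**

1 | 2,4,6-trihydroxybenzaldehyde | O=Cc1c(O)cc(O)cc1O | starting material
2 | 2-hydroxy-4,6-bis(methoxymethoxy)benzaldehyde | O=Cc1c(O)cc(OCOC)cc1OCOC | intermediate
3 | 2-formyl-3,5-bis(methoxymethoxy)phenyl N,N-diethylcarbamate | CCN(CC)C(=O)Oc1cc(OCOC)cc(OCOC)c1C=O | intermediate
4 | 2-(hydroxymethyl)-3,5-bis(methoxymethoxy)phenyl N,N-diethylcarbamate | CCN(CC)C(=O)Oc1cc(OCOC)cc(OCOC)c1CO | intermediate
5 | 3,5-bis(methoxymethoxy)-2-{[(triisopropylsilyl)oxy]methyl}phenyl N,N-diethylcarbamate | CCN(CC)C(=O)Oc1cc(OCOC)cc(OCOC)c1CO[Si](C(C)C)(C(C)C)C(C)C | intermediate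
6 | {2-[(diethylcarbamoyl)oxy]-4,6-bis(methoxymethoxy)-3-{[(triisopropylsilyl)oxy]methyl}phenyl}lithium | [Li]c1c(OCOC)cc(OCOC)c(CO[Si](C(C)C)(C(C)C)C(C)C)c1OC(=O)N(CC)CC | intermediate
7 | 3,5-bis(methoxymethoxy)-2-{[(triisopropylsilyl)oxy]methyl}-6-(trimethylsilyl)phenyl N,N-diethylcarbamate | CCN(CC)C(=O)Oc1c([Si](C)(C)C)c(OCOC)cc(OCOC)c1CO[Si](C(C)C)(C(C)C)C(C)C | intermediate
8 | 3,5-bis(methoxymethoxy)-2-{[(triisopropylsilyl)oxy]methyl}-6-(trimethylsilyl)phenol | Oc1c([Si](C)(C)C)c(OCOC)cc(OCOC)c1CO[Si](C(C)C)(C(C)C)C(C)C | intermediate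
9 | 3,5-bis(methoxymethoxy)-2-{[(triisopropylsilyl)oxy]methyl}-6-(trimethylsilyl)phenyl trifluoromethanesulfonate | COCOc1cc(OCOC)c([Si](C)(C)C)c(OS(=O)(=O)C(F)(F)F)c1CO[Si](C(C)C)(C(C)C)C(C)C | intermediate
10 | 2,4-dihydroxybenzaldehyde | O=Cc1ccc(O)cc1O | starting material
11 | 2,4-bis(methoxymethoxy)benzaldehyde | O=Cc1ccc(OCOC)cc1OCOC | intermediate
12 | 1-ethynyl-2,4-bis(methoxymethoxy)benzene | C#Cc1ccc(OCOC)cc1OCOC | intermediate
13 | {[2,4-bis(methoxymethoxy)phenyl]ethynyl}lithium | [Li]C#Cc1ccc(OCOC)cc1OCOC | intermediate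
14 | 3-[2,4-bis(methoxymethoxy)phenyl]prop-2-ynoic acid | OC(=O)C#Cc1ccc(OCOC)cc1OCOC | intermediate
15 | 3,5-bis(methoxymethoxy)-6-{[(triisopropylsilyl)oxy]methyl}benzyne (1,2-didehydrobenzene) | COCOC1=CC(OCOC)=C(CO[Si](C(C)C)(C(C)C)C(C)C)C#C1 | intermediate
16 | {2-({3-[2,4-bis(methoxymethoxy)phenyl]prop-2-ynoyl}oxy)-4,6-bis(methoxymethoxy)-3-{[(triisopropylsilyl)oxy]methyl}phenyl}caesium | COCOc1cc(OCOC)[c-]c(OC(=O)C#Cc2ccc(OCOC)cc2OCOC)c1CO[Si](C(C)C)(C(C)C)C(C)C.[Cs+] | intermediate
17 | caesium 2-{3-[2,4-bis(methoxymethoxy)phenyl]prop-2-ynoyl}-3,5-bis(methoxymethoxy)-6-{[(triisopropylsilyl)oxy]methyl}phenolate | COCOc1cc(OCOC)c(C(=O)C#Cc2ccc(OCOC)cc2OCOC)c([O-])c1CO[Si](C(C)C)(C(C)C)C(C)C.[Cs+] | intermediate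
18 | 2-[2,4-bis(methoxymethoxy)phenyl]-5,7-bis(methoxymethoxy)-8-{[(triisopropylsilyl)oxy]methyl}-4H-chromen-4-one | COCOc1cc(OCOC)c2c(=O)cc(-c3ccc(OCOC)cc3OCOC)oc2c1CO[Si](C(C)C)(C(C)C)C(C)C | intermediate
19 | 2-[2,4-bis(methoxymethoxy)phenyl]-8-(hydroxymethyl)-5,7-bis(methoxymethoxy)-4H-chromen-4-one | COCOc1cc(OCOC)c2c(=O)cc(-c3ccc(OCOC)cc3OCOC)oc2c1CO | intermediate
20 | 2-[2,4-bis(methoxymethoxy)phenyl]-5,7-bis(methoxymethoxy)-4-oxo-4H-chromene-8-carbaldehyde | COCOc1cc(OCOC)c2c(=O)cc(-c3ccc(OCOC)cc3OCOC)oc2c1C=O | intermediate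
21 | 6-methylhept-5-en-2-one | CC(=O)CCC=C(C)C | starting material
22 | 2,6-dimethylhept-5-en-2-ol | CC(C)=CCCC(C)(C)O | intermediate
23 | [(2,6-dimethylhept-5-en-2-yl)oxy]triethylsilane | CC(C)=CCCC(C)(C)O[Si](CC)(CC)CC | intermediate
24 | (2E)-2,6-dimethyl-6-[(triethylsilyl)oxy]hept-2-en-1-ol | OC/C(C)=C/CCC(C)(C)O[Si](CC)(CC)CC | intermediate
25 | 2-{(2E)-2,6-dimethyl-6-[(triethylsilyl)oxy]hept-2-en-1-yl}-4,4,5,5-tetramethyl-1,3,2-dioxaborolane | CC1(C)OB(C/C(C)=C/CCC(C)(C)O[Si](CC)(CC)CC)OC1(C)C | intermediate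
26 | 2-[2,4-bis(methoxymethoxy)phenyl]-5,7-bis(methoxymethoxy)-8-{(1S,2S)-5-methyl-2-(prop-1-en-2-yl)-1-[(4,4,5,5-tetramethyl-1,3,2-dioxaborolan-2-yl)oxy]-5-[(triethylsilyl)oxy]hexyl}-4H-chromen-4-one | C=C(C)[C@H](CCC(C)(C)O[Si](CC)(CC)CC)[C@H](OB1OC(C)(C)C(C)(C)O1)c1c(OCOC)cc(OCOC)c2c(=O)cc(-c3ccc(OCOC)cc3OCOC)oc12 | intermediate
27 | 2-[2,4-bis(methoxymethoxy)phenyl]-8-{(1S,2S)-1-hydroxy-5-methyl-2-(prop-1-en-2-yl)-5-[(triethylsilyl)oxy]hexyl}-5,7-bis(methoxymethoxy)-4H-chromen-4-one | C=C(C)[C@H](CCC(C)(C)O[Si](CC)(CC)CC)[C@H](O)c1c(OCOC)cc(OCOC)c2c(=O)cc(-c3ccc(OCOC)cc3OCOC)oc12 | intermediate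
28 | O-{(1S,2S)-1-{2-[2,4-bis(methoxymethoxy)phenyl]-5,7-bis(methoxymethoxy)-4-oxo-4H-chromen-8-yl}-5-methyl-2-(prop-1-en-2-yl)-5-[(triethylsilyl)oxy]hexyl} S-methyl carbonodithioate | C=C(C)[C@H](CCC(C)(C)O[Si](CC)(CC)CC)[C@H](OC(=S)SC)c1c(OCOC)cc(OCOC)c2c(=O)cc(-c3ccc(OCOC)cc3OCOC)oc12 | intermediate
29 | 2-[2,4-bis(methoxymethoxy)phenyl]-5,7-bis(methoxymethoxy)-8-{(2R)-5-methyl-2-(prop-1-en-2-yl)-5-[(triethylsilyl)oxy]hexyl}-4H-chromen-4-one | C=C(C)[C@H](CCC(C)(C)O[Si](CC)(CC)CC)Cc1c(OCOC)cc(OCOC)c2c(=O)cc(-c3ccc(OCOC)cc3OCOC)oc12 | intermediate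
30 | 2-{2,4-bis[(trimethylsilyl)oxy]phenyl}-8-{(2R)-5-methyl-2-(prop-1-en-2-yl)-5-[(triethylsilyl)oxy]hexyl}-5,7-bis[(trimethylsilyl)oxy]-4H-chromen-4-one | C=C(C)[C@H](CCC(C)(C)O[Si](CC)(CC)CC)Cc1c(O[Si](C)(C)C)cc(O[Si](C)(C)C)c2c(=O)cc(-c3ccc(O[Si](C)(C)C)cc3O[Si](C)(C)C)oc12 | intermediate
31 | 2-(2,4-dihydroxyphenyl)-5,7-dihydroxy-8-[(2R)-5-hydroxy-5-methyl-2-(prop-1-en-2-yl)hexyl]-4H-chromen-4-one | C=C(C)[C@H](CCC(C)(C)O)Cc1c(O)cc(O)c2c(=O)cc(-c3ccc(O)cc3O)oc12 | target

**Step count**

Total: 21 steps. Longest linear sequence: 14 steps (steps 1–7, 11–13, 18–21).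

**Steps most likely to fail**

1. Step 11 (aryne insertion). The C4a aryl anion may be protonated before it reaches the ester carbonyl, so that the sequence stops at an aryl ester. The carboxylate may also add at C4a, or fluoride may strip the silyl ether at 125 °C. Fallback: the pyranone would be built without an aryne, setting out from phenol 8. Ipso-iododesilylation (NIS, MeCN, 0 °C) should give 2-iodo-3,5-bis(methoxymethoxy)-6-{[(triisopropylsilyl)oxy]methyl}phenol F1. Carbonylative Sonogashira coupling of F1 with alkyne 12 (PdCl2(PPh3)2 cat., CO 1 atm, Et2NH, 60 °C) should give 3-[2,4-bis(methoxymethoxy)phenyl]-1-{2-hydroxy-4,6-bis(methoxymethoxy)-3-{[(triisopropylsilyl)oxy]methyl}phenyl}prop-2-yn-1-one F2. F2 is not isolated: the amine promotes its 6-endo cyclisation in the same flask, and the route is rejoined at flavone 18.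

2. Step 18 (allylboration). Facial selectivity may be poor at the doubly ortho-substituted aldehyde, and any loss of olefin geometry in 25 would leak into the syn adduct and lower the enantiopurity at C2''. Fallback: setting out from allylic alcohol 24, bromination (CBr4, PPh3, CH2Cl2, 0 °C) should give (2E)-1-bromo-2,6-dimethyl-6-[(triethylsilyl)oxy]hept-2-ene F3. An asymmetric Nozaki–Hiyama–Kishi allylation of aldehyde 20 with F3 (CrCl2 cat., chiral oxazoline–sulfonamide ligand, manganese powder, Cp2ZrCl2, MeCN) then follows. The allylchromium species equilibrates and adds anti whatever the halide geometry, and the ligand antipode that directs Si-face addition rejoins the route at alcohol 27.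

3. Step 5 (directed metalation). Lithiation may occur at the ring CH between the two methoxymethoxy groups or at the benzylic CH2 instead of between carbamate and methoxymethoxy, and the carbamoyl group may migrate if the aryllithium warms. Fallback: silicon would be placed through a halogen, setting out from phenol 2.
   - Bromination ortho to the free, chelated hydroxyl (NBS, CH2Cl2, 0 °C) should give 3-bromo-2-hydroxy-4,6-bis(methoxymethoxy)benzaldehyde F4; the regiochemistry would be checked before going on.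
   - NaBH4 reduction gives 2-bromo-6-(hydroxymethyl)-3,5-bis(methoxymethoxy)phenol F5, which is silylated at once at the primary hydroxyl (TIPSCl, imidazole) to 2-bromo-3,5-bis(methoxymethoxy)-6-{[(triisopropylsilyl)oxy]methyl}phenol F6.
   - Hexamethyldisilazane converts F6 into {2-bromo-3,5-bis(methoxymethoxy)-6-{[(triisopropylsilyl)oxy]methyl}phenoxy}trimethylsilane F7.
   - Bromine–lithium exchange on F7 (n-BuLi, THF, −78 °C) triggers a 1,3 O-to-C silyl shift, and Tf2O added to the same flask rejoins the route at triflate 9.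

Further compounds
F1 | step 11 | 2-iodo-3,5-bis(methoxymethoxy)-6-{[(triisopropylsilyl)oxy]methyl}phenol | Oc1c(I)c(OCOC)cc(OCOC)c1CO[Si](C(C)C)(C(C)C)C(C)C
F2 | step 11 | 3-[2,4-bis(methoxymethoxy)phenyl]-1-{2-hydroxy-4,6-bis(methoxymethoxy)-3-{[(triisopropylsilyl)oxy]methyl}phenyl}prop-2-yn-1-one | COCOc1cc(OCOC)c(C(=O)C#Cc2ccc(OCOC)cc2OCOC)c(O)c1CO[Si](C(C)C)(C(C)C)C(C)C
F3 | step 18 | (2E)-1-bromo-2,6-dimethyl-6-[(triethylsilyl)oxy]hept-2-ene | BrC/C(C)=C/CCC(C)(C)O[Si](CC)(CC)CC
F4 | step 5 | 3-bromo-2-hydroxy-4,6-bis(methoxymethoxy)benzaldehyde | O=Cc1c(O)c(Br)c(OCOC)cc1OCOC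
F5 | step 5 | 2-bromo-6-(hydroxymethyl)-3,5-bis(methoxymethoxy)phenol | OCc1c(O)c(Br)c(OCOC)cc1OCOC
F6 | step 5 | 2-bromo-3,5-bis(methoxymethoxy)-6-{[(triisopropylsilyl)oxy]methyl}phenol | Oc1c(Br)c(OCOC)cc(OCOC)c1CO[Si](C(C)C)(C(C)C)C(C)C
F7 | step 5 | {2-bromo-3,5-bis(methoxymethoxy)-6-{[(triisopropylsilyl)oxy]methyl}phenoxy}trimethylsilane | C[Si](C)(C)Oc1c(Br)c(OCOC)cc(OCOC)c1CO[Si](C(C)C)(C(C)C)C(C)C
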